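Minutes of the meeting on this flask.

The meeting opened on what stays the same in a closed flask: counted as J, the solid, Q, Q.Z, X and Q2 together keep to the charge, and the step between Q.Z and X only moves material from one to the other. The questions were these.

J 0.022 M; Z 0.0330 M; time 3.0 min

* how much Q.Z there is at 3.0 min, in percent of the J charged
* the change that raises the amount of Q.Z at 3.0 min, in percent of the J charged most ("none" if none brings more than 2 percentage points) (Monday's / Sunday's / Friday's / none)
* amount of Q.Z at 3.0 min, in percent of the J charged, after Monday's

- Monday's: doubling the dissolution coefficient of step 3, all else as stated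
- Sunday's: doubling the solubility in step 3, all else as stated
- Friday's: doubling the amount of Z, all else as stated

- in percentages every species weighs as the J in it: one Q2 counts as two
- for a step with 2 of a species take k times the square, and two of it per event
- as a solid, counted per litre of solution: J
- at the start none of J is in solution
- run time (flask): 3.0 min

    Q + Z → Q.Z (k1 = 46 M⁻¹ s⁻¹)
    Q.Z ⇌ X (K2 = 1.2, k2 = 0.0024 s⁻¹)
    J ⇌ Q, rate k3*(cs3 - [Q]) while solid is left; crystals form when [Q] > cs3 (cs3 = 17 mM, k3 = 0.012 s⁻¹)
    2 Q → Q2 (k4 = 30 M⁻¹ s⁻¹)

A colleague argued that the dissolving is the rate-limiting step, since Z takes up Q at 1.52 s⁻¹ against the solid's coefficient of 0.012 s⁻¹. So c_Q starts near 0.134 mM and climbs as Z is used, towards 0.403 mM on the Z that is over once J is through, and J, the limiting reagent, feeds in evenly for 1.80 min. Another speaker raised the pairing of Q into Q2, and I set it aside, since at that higher c_Q it takes Q at 0.0242 s⁻¹ against 0.506 s⁻¹ by that remaining Z.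

I argued that the end state turns on the age of the Q.Z. The yardstick is the relaxation half-life 2.63 min, the time in which the distance of Q.Z from its resting share halves, both directions together. The resting share is 45.5%. Fed evenly, the Q.Z is on average 2.10 min old at 3.0 min, which is 0.800 half-lives, so I committed to 76.8%. Monday's and Sunday's each halve the feed time, which makes the Q.Z older, 2.55 min, and gives 73.3%. Friday's leaves the feed time as it was, so my answer was none.

The forecast was read out: 76%, best change none, and 71.4% after Monday's, with the words “Averaging over the feed period leaves Q.Z fraction ≈ 0.772 at 180 s”. Both its amounts lie below mine.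

The simulation gives 76.2%, best change none, and 71.6% after Monday's.

In the flask, half of the turning of Q + Z into Q.Z was done by 0.917 min, which leaves that halfway point 2.08 min behind the reading, shorter than the relaxation half-life of 2.63 min, and Q.Z reads 76.2% against 22.4% of X. Read at 5.0 min, the same flask has 1.55 half-lives behind that point, which reckons to 64.1% as Q.Z, and it holds 63.3%.

All constants were set for the occasion; the run is a simulation.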